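The numbers in the tables are calculated on assumed constants, noise included.

20.6 mM s⁻¹ was the number I read first: the target formed per second in the epsilon run up to 40.0 s. Free catalyst at 41 mM against 14 mM in the zeta run, a factor of 2.93, moved the target at that time from 45% to 55%, a factor of 1.22. So I took this rate for the supply of the gas and called it the gas ceiling. From the zeta run's last reading, 72% at 80.0 s, I took a constant of 1.14 M⁻¹ s⁻¹. That constant times substrate times free catalyst I called the demand. My rule was that a flask runs at the smaller of demand and ceiling, and the comparison drifts, since demand falls as substrate goes while the ceiling stays.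

| flask | substrate | gas | free catalyst | remark | time |
|---|---|---|---|---|---|
| delta | 1.5 M | 88 mM (held) | 4.3 mM | run made earlier |  |
| zeta | 1.5 M | 88 mM (held) | 14 mM | run made earlier |  |
| epsilon | 1.5 M | 88 mM (held) | 41 mM | run made earlier |  |
| eta | 1.7 M | 88 mM (held) | 15 mM | run made earlier |  |
| birch | 0.80 M | 88 mM (held) | 4.0 mM |  | 2.5 min |
| cedar | 1.5 M | 88 mM (held) | 5.0 mM |  | 2.5 min |
| larch | 1.5 M | 88 mM (held) | 15 mM |  | 2.5 min |
| alder | 2.5 M | 88 mM (held) | 50 mM |  | 2.5 min |
| maple | 2.5 M | 88 mM (held) | 8.0 mM |  | 2.5 min |

- delta (time / s: target / %): 15.0: 6; 30.0: 15; 50.0: 24; 60.0: 26; 80.0: 31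
- zeta (time / s: target / %): 10.0: 10; 12.0: 15; 20.0: 23; 40.0: 45; 80.0: 72
- epsilon (time / s: target / %): 10.0: 14; 20.0: 30; 40.0: 55; 50.0: 65; 80.0: 94
- eta (time / s: target / %): 10.0: 11; 20.0: 23; 40.0: 41; 50.0: 49; 80.0: 71

(standard deviation of a reading: 1.5 percentage points)

- at the start none of the gas is in solution

1. all flasks from highest to lowest amount of target, in percent of the substrate charged, at 2.5 min (birch / cedar / larch / alder / maple)
2. the same order at 30 s (birch / cedar / larch / alder / maple)
3. the amount of target, in percent of the substrate charged of the flask you put first, at 2.5 min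
4. the amount of target, in percent of the substrate charged of the flask you put last, at 2.5 min

I kept the books on alder, with substrate as the limiting reagent, charged at 2.5 M. Alder's starting demand by my reckoning was 142 mM s⁻¹, far above the ceiling, so I booked the first entry at the ceiling. In my books for alder that entry ran until demand fell to the ceiling, at a substrate of 0.363 M, so I booked 2.14 M as target in 104 s. The second entry for alder was the remainder, reckoned as a pseudo-first-order tail with 0.0568 s⁻¹ for the rest of 2.5 min, which left 0.0260 M unconverted in my books. The whole catalyst charge of alder equals 2.00% of its substrate, so I booked nothing as held on catalyst. The books closed at 99.0% target for alder at 2.5 min, and at 30 s the ceiling gave alder 24.7%.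

The forecast gave alder > larch > maple > cedar > birch at 2.5 min and larch > alder > maple > cedar > birch at 30 s, with 97% for the first flask, lower than my figure, and 50% for the last, holding that “gas transfer limits the rate”.

The flasks gave alder > larch > maple > cedar > birch and larch > alder > maple > cedar > birch, with 99.1% in alder and 56.6% in birch, and alder stood at 24.7% at 30 s.

    substrate + free catalyst → catalyst intermediate A (k = 1.50 M⁻¹ s⁻¹)
    coupling partner + catalyst intermediate A ⇌ catalyst intermediate B (K = 12.0 M⁻¹, k = 960 M⁻¹ s⁻¹)
    catalyst intermediate B ⇌ by-product + catalyst intermediate C (K = 0.530 M, k = 180 s⁻¹)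
    catalyst intermediate C → free catalyst + target (k = 28.0 s⁻¹)
    gas ⇌ coupling partner, rate k5*(csat - [coupling partner]) (kL = 0.240 s⁻¹)

What birch lacked at 2.5 min was mainly a matter of the time of reading, for birch stood at 56.6% then and at >99.9% at 25.0 min. I carried the same ceiling to larch, with 15 mM of free catalyst. By my reckoning the demand of larch met the ceiling at a substrate of 1.21 M, after 14.1 s, and the tail then left 7.95% of the substrate charged. Larch held 6.22% of its substrate at 2.50 min.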